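The constants used here were set for the occasion.

The constant of the over-reaction step, 1.20 /M/min, is smaller than the constant that loads free catalyst, 30.7 /M/min, yet it acts on target for as long as target stays in the vessel.

| setting | ochre | grey | violet | amber |
|---|---|---|---|---|
| substrate | 0.10 M | 0.10 M (fed, over 1.25 h) | 0.10 M | 0.10 M |
| reagent | 0.0950 M | 0.0950 M | 0.0950 M (fed, over 1.25 h) | 0.0950 M |
| capture agent | 0.100 M | 0.100 M | 0.100 M | 0.100 M |
| free catalyst | 2.0 mM | 2.0 mM | 2.0 mM | 2.0 mM |
| time | 2.5 h | 2.5 h | 2.5 h |  |
| remark | a closed flask charged with all of it at once and left for 2.5 h | all but substrate at the start; substrate goes in evenly over 1.25 h, the run ends at 2.5 h | a stirred flask in which reagent is dosed at a steady rate over 1.25 h without added volume, worked up at 2.5 h | one stirred flow tank at steady state, fed with the mixture as stated, mean residence time 2.5 h |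

    catalyst intermediate A → released group + catalyst intermediate B (k1 = 4.02 /min)
    substrate + catalyst intermediate B → catalyst intermediate C (k2 = 12.5 /M/min)
    catalyst intermediate C → free catalyst + target (k3 = 6.96 /min)
    reagent + target → over-reaction product (k4 = 1.20 /M/min)
    reagent + free catalyst → catalyst intermediate A (k5 = 30.7 /M/min)
    capture agent + catalyst intermediate B → trapped intermediate (k6 = 5.75 /M/min)

- the stated concentrations are those of everything mixed, before any reaction; amounts are the same in each set-up
- the feed brings no volume worth counting
- run time (ochre): 2.5 h

- the set-up with the highest share of target in all that became target or over-reaction product, at the outlet or at the end ("none" if the first two lie within 2 percentage points) (ochre / grey / violet / amber / none)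
- share of target in all that became target or over-reaction product, at the outlet or at the end, ochre
- share of target in all that became target or over-reaction product, at the outlet or at the end, grey
- share of target in all that became target or over-reaction product, at the outlet or at the end, violet
- share of target in all that became target or over-reaction product, at the outlet or at the end, amber

Turned round, the question is what the numbers must show for target to hold more than half of the pair target plus over-reaction product. With [reagent] nearly steady, target suffers a pseudo-first-order loss, and its half-life with reagent as charged is 6.08 min, far shorter than 2.5 h. Let E be the over-reaction constant times [reagent] times the residence time. In amber, a steady balance sends target out through the outlet and into over-reaction product in the ratio 1 to E, so the share is 1/(1 + E). A majority of target needs E below 1. With reagent as charged, a first round gives E = 17.1, far above that, and a share of 5.52%.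

A second round corrects [reagent]. At catalyst intermediate B, substrate competes with capture agent, and as charged each catalyst makes on average n = 2.17 targets before it is trapped. Reagent is therefore spent on 1 + n passes through the cycle, and again on the part of the target that over-reacts, which is 10.5 mM in all. By this reckoning, that leaves about 0.0845 M in amber. The exposure of target, the over-reaction constant times [reagent] times the residence time, becomes 15.2, and the share in amber becomes 6.17%.

In ochre, the passes last about 4.07 min, much less than the run, so target formed early meets nearly that exposure in full, and hardly any survives. This reckoning goes no further than ochre and amber, and it puts amber above ochre.

The forecast names amber, with 6.1% (range 5% to 7.5%) for amber and <0.001%, <0.001% and <0.001% for ochre, grey and violet, on the ground that the tank “keeps fresh target at the outlet”.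

The simulation gives 6.13% for amber, more than the 0%, 0% and 0% for ochre, grey and violet, so the best set-up is amber. Over-reaction product in amber stands at 3.88% of the substrate charged. With the residence time ten times as long and [reagent] taken as reckoned, the exposure is 152, so the share should be 0.654%, and the tank at that residence time gives 0.653%.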